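# Proposed synthesis of CNP0271389.1 by oxa-[4+2] cycloaddition of a flavonyl stilbene with a salicyl oxocarbenium ion

## Analysis of the target

The target (22) is a 3,8''-linked biflavonoid: a 5,7,4'-trihydroxyflavanone (rings A, B and C) is bonded through C3 to C8'' of a 5'',7'',4'''-trioxygenated flavone, and O7'' of the flavone carries a hydrogen sulfate. It has two stereocentres, both in ring C: C2 (R, bearing the 4-hydroxyphenyl group) and C3 (S, bearing the flavone). They are trans, so both aryl groups are pseudo-equatorial and H2 and H3 are anti. C3 is alpha to the C4 ketone and carries an aryl group, so it enolises easily. Trans is the thermodynamic isomer, but under base the enolate expels O1 (retro-oxa-Michael reaction) and the configuration at C2 is lost, so no basic step may follow formation of the ketone. The aryl sulfate is cleaved by acid and by solvolysis and sits on one of six phenolic oxygens, so O7'' must be the only reactive hydroxyl when the sulfate is introduced and the last deprotection must be neutral. The synthesis is hard because the C3–C8'' bond joins a stereocentre to a di-ortho-substituted arene carbon and the absolute configuration has to be set next to this crowded bond. The plan rests on one feature: C2 and C3 with their two aryl groups have the connectivity of an (E)-1,2-diarylethene, and O1–C8a–C4a–C4 is a salicylaldehyde unit, so ring C is the [4+2] adduct of a salicyl heterodiene and a stilbene whose second aryl group is the flavone.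

## Retrosynthetic reasoning

**22 to 20 (four O–benzyl bonds).** With six phenolic oxygens and a sulfate that tolerates neither acid nor base for long, the last step must be neutral. The tetrabenzyl sulfate salt 20 is therefore debenzylated by hydrogenolysis and only then protonated. This fixes benzyl as the group on O5, O7, O4' and O4'''.

**20 to 18 (the S–O bond).** Sulfation is selective only if O7'' is the single reactive hydroxyl. In 18 the only other free hydroxyl is 5''-OH, which is locked in a hydrogen bond to the C4'' carbonyl and does not react with mild sulfating agents, so it needs no protecting group.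

**18 to 17 (the two ester C–O bonds at O5'' and O7'').** The acetates are removed by acid-catalysed alcoholysis, not by base, because base would enolise C3 and open ring C. They are removed only after C4 has become a ketone: a free 7''-OH beside a C4 cation would close a five-membered ether ring onto C4.

**17 to 16 to 15 (oxidation level of C4).** The ketone comes from the benzylic alcohol 16, and this from the benzylic methyl ether 15. The electron-rich ring A makes the C4–O bond of 15 labile to very mild aqueous acid.

**15 to 10 and 14 (C3–C4 and O1–C2, the key disconnection).** Cutting here removes ring C and all stereocentres in one operation and leaves two flat pieces: the stilbene 10 and the acetal 14, which forms in the flask from aldehyde 12 and trimethyl orthoformate 13. The crowded C3–C8'' bond becomes an sp2–sp2 bond that is easy to make. The forward reaction must do three things: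

- Bond C4 to the alkene carbon that carries the flavone.
- Keep the aryl groups trans.
- Select one alkene face.

The first point decides the protecting groups of 10. With ether groups on O5'' and O7'' the flavone ring would be a 2,4,6-trioxygenated aryl group, a better cation stabiliser than 4-benzyloxyphenyl, and the addition would be expected to run the wrong way round. As acetates these oxygens no longer donate, and the 4-benzyloxyphenyl group alone directs the addition.

**10 to 6 and 9 (the C8''–vinyl bond).** A Heck coupling of aryl iodide 6 with 4-benzyloxystyrene 9 gives the (E)-alkene directly. An allyl ether on O7'' was ruled out: an aryl–palladium species ortho to an allyloxy group cyclises onto the allyl double bond. Acetates have no such pathway.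

**6 to 5 to 4 to 3 to 2 to 1 (the C8–I bond and the order of protecting groups).** Iodination goes to C8 only while O5 and O7 are ethers; a free 5-OH directs to C6 and esters deactivate the ring. The sequence from apigenin 1 is therefore:

- The most acidic 7-OH is capped as an acetal (2).
- O4' and O5 are benzylated (3).
- C8 is iodinated (4).
- The 7-O-acetal and the peri 5-O-benzyl group are removed together by acid (5), leaving only the 4'-O-benzyl ether.
- The two free hydroxyls are acetylated (6).

**12 to 11 and 9 to 7.** Aldehyde 12 is the dibenzyl ether of 2,4,6-trihydroxybenzaldehyde 11; the chelated hydroxyl stays free and becomes O1. Styrene 9 is made from 4-acetoxystyrene 7 by ester cleavage and benzylation in one flask.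

## Alternatives that were turned down

**Alternative 1:** Ring A of the flavanone is disconnected at C4a–C5 and C8–C8a. In the forward step the bis(silyloxy)diene A3 adds across the C5=C6 double bond of the sulfinyl dihydropyranone A2, which already holds O1, C2, C3, C4 and both aryl groups. Loss of the sulfinyl and methoxy groups then aromatises the new ring to the 5,7-dihydroxyflavanone A1.

- For: ring A arrives with both oxygens in place and C4 already a ketone, so the two-step oxidation-level adjustment of the chosen route is not needed. No cation is involved, so the flavone may keep ether protecting groups. On these two points it is stronger.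
- Against: A2 itself contains the crowded C3–C8'' bond and both stereocentres, which need a separate asymmetric construction. They must then survive sulfinylation of a beta-alkoxy enone that can open by retro-oxa-Michael reaction. The double bond of A2 is a vinylogous ester and a poor dienophile. A1 has free 5- and 7-OH, so O7 must be protected again before O7'' can be unmasked and sulfated.
- Comparison: the chosen route makes ring C and both stereocentres in one step from flat precursors and needs fewer protecting-group operations after the ring is formed.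

**Alternative 2:** The benzene ring A of the flavone is disconnected at C8''–C8a'', C6''–C7'' and C4a''–C8a''. In the forward step the flavan ynol silyl ether A5 and 3-ethoxycyclobutenone A6 are heated; ring opening, [2+2] addition, a second ring opening and a six-electron electrocyclisation give the arene A4.

- For: the hindered arene is grown on C3 instead of being coupled, so there is no cross-coupling at a di-ortho-substituted carbon and no regiochemical question in ring C. The regiochemistry of the benzannulation is dependable. On these points it is stronger.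
- Against: A4 is only one ring of the flavone. The pyranone ring with its aryl group must still be built on C4a'' and O1'' in several steps on a hindered phenol. O5'' arrives as an ethyl ether, and conditions that cleave it would also cleave the benzyl ethers. A5 needs a stereodefined 3-alkynylflavan, so the stereochemical problem is again solved separately.
- Comparison: it is the longest of the four. The chosen route takes the complete flavone from commercial 1.

**Alternative 3:** Ring C is disconnected at O1–C8a and C4–C4a. In the forward step fluoride releases an aryne from A9; the ring oxygen of the beta-lactone A8 adds to it and the aryl anion attacks the lactone carbonyl. The net insertion into the acyl–O bond gives the chromanone A7.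

- For: it is the most direct plan. Ring C closes at the ketone oxidation level with all protecting groups in place. C2 and C3 are carried over unchanged from a lactone whose trans geometry and absolute configuration could come from asymmetric ketene–aldehyde [2+2] chemistry. The 3-alkoxy group of the aryne directs the addition so that O1 and C4 end on the right carbons. In redox economy and in steps after the key step it is better than the chosen route.
- Against: a lactone ring oxygen is a weak nucleophile towards an aryne, and insertion into an ester acyl–O bond is not an established reaction type. A beta-aryl beta-lactone with an alpha-aryl group decarboxylates on warming to a stilbene-type alkene and epimerises at C3 under basic fluoride. A8 needs an acetic acid arm on the hindered flavone carbon.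
- Comparison: the chosen route relies on a cycloaddition class with close analogy for aryl alkenes, and its selectivity can be tuned through protecting groups and the catalyst.

Key step: step 9

**Assumptions.**

- The (R)-configured catalyst is taken to give the flavan 15 as drawn; if the facial sense is the opposite, its (S)-enantiomer is used and nothing else changes.
- C4 of 15 and 16 is drawn as the expected 2,4-cis epimer; the other epimer converges in step 11.
- The descriptor at C3 changes from R (15, 16) to S (17 onwards) without any change in geometry, because C4 outranks C2 once it is a carbonyl carbon.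

## Route

Step 1
Reactants: 1 apigenin (5,7-dihydroxy-2-(4-hydroxyphenyl)-4H-chromen-4-one)
Product: 2 7-O-(methoxymethyl)apigenin (5-hydroxy-2-(4-hydroxyphenyl)-7-(methoxymethoxy)-4H-chromen-4-one)
Conditions: MOMCl (1.05 equiv), K2CO3 (1.0 equiv), DMF, 0 °C → rt
Reagents that add atoms: chloromethyl methyl ether, COCCl
Why: Williamson-type O-alkylation; the 7-OH is the most acidic phenol (a vinylogous acid through the C4 carbonyl), so one equivalent of base gives mainly the 7-phenoxide, while the 4'-OH is less acidic and the 5-OH is chelated.

Step 2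
Reactants: 2 7-O-(methoxymethyl)apigenin
Product: 3 5,4'-di-O-benzyl-7-O-(methoxymethyl)apigenin (5-benzyloxy-2-(4-benzyloxyphenyl)-7-(methoxymethoxy)-4H-chromen-4-one)
Conditions: BnBr (3 equiv), K2CO3 (3 equiv), DMF, 70 °C
Reagents that add atoms: benzyl bromide, BrCc1ccccc1
Why: Williamson benzylation; excess reagent and heat also alkylate the hydrogen-bonded 5-OH, and the acetal is stable to base.

Step 3
Reactants: 3 5,4'-di-O-benzyl-7-O-(methoxymethyl)apigenin
Product: 4 5,4'-di-O-benzyl-8-iodo-7-O-(methoxymethyl)apigenin (5-benzyloxy-2-(4-benzyloxyphenyl)-8-iodo-7-(methoxymethoxy)-4H-chromen-4-one)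
Conditions: NIS (1.05 equiv), TFA (0.2 equiv), MeCN–CH2Cl2, 0 °C → rt, dark
Reagents that add atoms: N-iodosuccinimide, O=C1CCC(=O)N1I
Why: Electrophilic aromatic iodination; 5,7-dialkoxyflavones without a free 5-OH are substituted at C8, because C6 is flanked by two alkoxy groups, and ring B is deactivated by conjugation with the enone.

Step 4
Reactants: 4 5,4'-di-O-benzyl-8-iodo-7-O-(methoxymethyl)apigenin
Product: 5 4'-O-benzyl-8-iodoapigenin (2-(4-benzyloxyphenyl)-5,7-dihydroxy-8-iodo-4H-chromen-4-one)
Conditions: conc. HCl–AcOH (1:10), 50 °C
Reagents that add atoms: none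
Why: Acid hydrolysis of the acetal together with chelation-assisted acidolysis of the peri 5-O-benzyl ether (the protonated C4 carbonyl is hydrogen-bonded to O5 and makes it the leaving group); the 4'-O-benzyl ether lacks this assistance and should remain.

Step 5
Reactants: 5 4'-O-benzyl-8-iodoapigenin
Product: 6 5,7-di-O-acetyl-4'-O-benzyl-8-iodoapigenin (2-(4-benzyloxyphenyl)-8-iodo-4-oxo-4H-chromene-5,7-diyl diacetate)
Conditions: Ac2O (6 equiv), DMAP (0.1 equiv), pyridine, 50 °C
Reagents that add atoms: acetic anhydride, CC(=O)OC(C)=O
Why: DMAP-catalysed acylation, warm enough to esterify the chelated 5-OH; the two acetates turn ring A of the flavone from an electron donor into an acceptor, which the regiochemistry of step 9 requires.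

Step 6
Reactants: 7 4-acetoxystyrene
Product: 9 4-benzyloxystyrene, via potassium 4-vinylphenoxide 8 (not isolated)
Conditions: KOH (2.2 equiv), DMSO, rt; then BnBr (1.1 equiv), rt
Reagents that add atoms: benzyl bromide, BrCc1ccccc1
Why: Saponification of the aryl acetate followed by Williamson benzylation of the phenoxide in the same flask, so the polymerisable free 4-vinylphenol is never isolated.

Step 7
Reactants: 6 5,7-di-O-acetyl-4'-O-benzyl-8-iodoapigenin; 9 4-benzyloxystyrene
Product: 10 (E)-5,7-diacetoxy-2-(4-benzyloxyphenyl)-8-[2-(4-benzyloxyphenyl)ethenyl]-4H-chromen-4-one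
Conditions: Pd(OAc)2 (5 mol %), P(o-tol)3 (10 mol %), Et3N (2 equiv), MeCN, 85 °C
Reagents that add atoms: none
Why: Mizoroki–Heck reaction; zerovalent palladium inserts into the electron-poor C8–I bond, syn-carbopalladation at the terminal carbon of the styrene and syn beta-hydride elimination give the (E)-1,2-diarylethene. No alkene sits ortho to the aryl–palladium bond, so no cyclisation competes, and aryl acetates tolerate the amine base in MeCN.

Step 8
Reactants: 11 2,4,6-trihydroxybenzaldehyde
Product: 12 2-hydroxy-4,6-bis(benzyloxy)benzaldehyde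
Conditions: BnBr (2.05 equiv), K2CO3 (2.1 equiv), DMF, rt
Reagents that add atoms: benzyl bromide, BrCc1ccccc1
Why: Williamson benzylation; the 4-OH and one ortho-OH react, while the last ortho-OH is held in a hydrogen bond to the formyl group and stays free to become O1.

Step 9
Reactants: 10 (E)-5,7-diacetoxy-2-(4-benzyloxyphenyl)-8-[2-(4-benzyloxyphenyl)ethenyl]-4H-chromen-4-one; 12 2-hydroxy-4,6-bis(benzyloxy)benzaldehyde; 13 trimethyl orthoformate
Product: 15 8-[(2R,3R,4R)-5,7-bis(benzyloxy)-2-(4-benzyloxyphenyl)-4-methoxychroman-3-yl]-2-(4-benzyloxyphenyl)-4-oxo-4H-chromene-5,7-diyl diacetate (2,3-trans, 3,4-trans), via 2-hydroxy-4,6-bis(benzyloxy)benzaldehyde dimethyl acetal 14 (not isolated)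
Conditions: 12 (2.0 equiv, added over 10 h), 13 (5 equiv), (R)-3,3'-bis(2,4,6-triisopropylphenyl)-1,1'-binaphthyl-2,2'-diyl hydrogen phosphate [(R)-TRIP, 10 mol %], CH2Cl2, 0 °C → rt
Reagents that add atoms: none
Why: The acid converts 12 and 13 into acetal 14 and ionises it to the 2-hydroxyaryl oxocarbenium ion, a protonated ortho-quinone methide paired with the chiral phosphate. Its electrophilic carbon (the future C4) bonds to the alkene carbon that carries the flavone, positive charge builds up on the carbon bearing the 4-benzyloxyphenyl group, and the phenolic oxygen closes on it; this is an inverse-electron-demand oxa-[4+2] cycloaddition, concerted but asynchronous, that forms C3–C4 and O1–C2 and closes the six-membered ring C. The closest known reaction type is the acid-promoted cycloaddition of ortho-quinone methides and salicylaldehyde-acetal oxocarbenium ions with styrenes and 1-arylpropenes to 2-aryl-4-alkoxychromans, including versions catalysed by chiral binaphthyl phosphoric acids. C2 and C3 become trans because the addition is suprafacial on the (E)-alkene; if closure is stepwise, the benzylic C2–O bond can re-ionise and settle in the diequatorial trans form without touching C3. Their absolute configuration comes from the phosphate, which is hydrogen-bonded to the phenol and ion-paired with the cation and so leaves one alkene face open. C4 is set by endo approach (expected 2,4-cis) and is destroyed in step 11. The step needs the cation to form next to the 4-benzyloxyphenyl group; the two acetoxy groups and the pyranone carbonyl make the flavone ring a poor donor and secure this. It also needs the alkene to compete with Friedel–Crafts attack on the electron-rich ring of 14, which is why 12 is added slowly to keep 14 dilute.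

Step 10
Reactants: 15 the 4-methoxyflavan
Product: 16 8-[(2R,3R,4R)-5,7-bis(benzyloxy)-2-(4-benzyloxyphenyl)-4-hydroxychroman-3-yl]-2-(4-benzyloxyphenyl)-4-oxo-4H-chromene-5,7-diyl diacetate
Conditions: TsOH·H2O (5 mol %), THF–H2O (4:1), 0 °C → rt; NaHCO3 quench
Reagents that add atoms: water, O
Why: SN1 solvolysis; the 5,7-dibenzyloxy ring ionises the benzylic C4–OMe bond under very mild acid and water in large excess captures the cation. The acetates stay on, so no phenol is near the cation, and the configuration at C4 does not matter.

Step 11
Reactants: 16 the flavan-4-ol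
Product: 17 8-[(2R,3S)-5,7-bis(benzyloxy)-2-(4-benzyloxyphenyl)-4-oxochroman-3-yl]-2-(4-benzyloxyphenyl)-4-oxo-4H-chromene-5,7-diyl diacetate
Conditions: Dess–Martin periodinane (1.5 equiv), pyridine (5 equiv), CH2Cl2, 0 °C → rt
Reagents that add atoms: none
Why: Dess–Martin oxidation of the secondary benzylic alcohol, buffered with pyridine so that the acetic acid released cannot re-ionise C4; pyridine is too weak to open ring C, and 2,3-trans is the thermodynamic arrangement at C3 in any case.

Step 12
Reactants: 17 the flavanone diacetate
Product: 18 (2R,3S)-5,7-bis(benzyloxy)-2-(4-benzyloxyphenyl)-3-[2-(4-benzyloxyphenyl)-5,7-dihydroxy-4-oxo-4H-chromen-8-yl]chroman-4-one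
Conditions: HCl (1.25 M in MeOH)–THF (1:1), rt
Reagents that add atoms: none
Why: Acid-catalysed transesterification of the two aryl acetates; acid is used because base would enolise C3 and open ring C, and the ketone now prevents any cation chemistry at C4. Should the peri 5-O-benzyl ether be partly lost, the chelated phenol formed is inert in step 13 and is freed in step 14 anyway.

Step 13
Reactants: 18 the 5'',7''-diol
Product: 20 sodium 8-[(2R,3S)-5,7-bis(benzyloxy)-2-(4-benzyloxyphenyl)-4-oxochroman-3-yl]-2-(4-benzyloxyphenyl)-5-hydroxy-4-oxo-4H-chromen-7-yl sulfate, via pyridinium salt of the 7''-sulfate 19 (not isolated)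
Conditions: SO3·pyridine (5 equiv), pyridine, rt → 35 °C; then aq. NaHCO3 (to pH 7–8), 0 °C
Reagents that add atoms: sulfur trioxide–pyridine complex, O=S(=O)([O-])[n+]1ccccc1; sodium hydrogen carbonate, [Na+].OC([O-])=O
Why: O-sulfation with an SO3–amine complex; O7'' is the only hydroxyl not locked in a hydrogen bond to a carbonyl group, and the chelated 5''-OH does not react under these conditions. The sodium salt is made because a pyridinium counter-ion would inhibit the hydrogenolysis.

Step 14
Reactants: 20 the tetrabenzyl sodium sulfate
Product: 22 8-[(2R,3S)-5,7-dihydroxy-2-(4-hydroxyphenyl)-4-oxochroman-3-yl]-5-hydroxy-2-(4-hydroxyphenyl)-4-oxo-4H-chromen-7-yl hydrogen sulfate (the target), via debenzylated sodium sulfate salt 21 (not isolated)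
Conditions: H2 (1 atm), Pd/C (10 wt %), THF–MeOH, rt; filter; aq. HCl (1.0 equiv), 0 °C; C18 desalting (H2O, then MeCN–H2O), lyophilisation
Reagents that add atoms: none
Why: Hydrogenolysis of the four benzyl ethers over Pd/C under neutral conditions, which aryl sulfate salts, the flavone double bond and the flavanone tolerate; one equivalent of acid in the cold then protonates the sulfate. The free acid should be kept cold, and salt 21 is the better form for storage.

## Compound list

1 | apigenin | O=c1cc(-c2ccc(O)cc2)oc2cc(O)cc(O)c12 | starting material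
2 | 7-O-(methoxymethyl)apigenin | O=c1cc(-c2ccc(O)cc2)oc2cc(OCOC)cc(O)c12 | intermediate
3 | 5,4'-di-O-benzyl-7-O-(methoxymethyl)apigenin | O=c1cc(-c2ccc(OCc3ccccc3)cc2)oc2cc(OCOC)cc(OCc3ccccc3)c12 | intermediate
4 | 5,4'-di-O-benzyl-8-iodo-7-O-(methoxymethyl)apigenin | O=c1cc(-c2ccc(OCc3ccccc3)cc2)oc2c(I)c(OCOC)cc(OCc3ccccc3)c12 | intermediate
5 | 4'-O-benzyl-8-iodoapigenin | O=c1cc(-c2ccc(OCc3ccccc3)cc2)oc2c(I)c(O)cc(O)c12 | intermediate
6 | 5,7-di-O-acetyl-4'-O-benzyl-8-iodoapigenin | CC(=O)Oc1cc(OC(C)=O)c2c(=O)cc(-c3ccc(OCc4ccccc4)cc3)oc2c1I | intermediate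
7 | 4-acetoxystyrene | CC(=O)Oc1ccc(C=C)cc1 | starting material
8 | potassium 4-vinylphenoxide | [K+].[O-]c1ccc(C=C)cc1 | intermediate
9 | 4-benzyloxystyrene | C=Cc1ccc(OCc2ccccc2)cc1 | intermediate
10 | (E)-5,7-diacetoxy-2-(4-benzyloxyphenyl)-8-[2-(4-benzyloxyphenyl)ethenyl]-4H-chromen-4-one | CC(=O)Oc1cc(OC(C)=O)c2c(=O)cc(-c3ccc(OCc4ccccc4)cc3)oc2c1/C=C/c1ccc(OCc2ccccc2)cc1 | intermediate
11 | 2,4,6-trihydroxybenzaldehyde | O=Cc1c(O)cc(O)cc1O | starting material
12 | 2-hydroxy-4,6-bis(benzyloxy)benzaldehyde | O=Cc1c(O)cc(OCc2ccccc2)cc1OCc1ccccc1 | intermediate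
13 | trimethyl orthoformate | COC(OC)OC | starting material
14 | 2-hydroxy-4,6-bis(benzyloxy)benzaldehyde dimethyl acetal | COC(OC)c1c(O)cc(OCc2ccccc2)cc1OCc1ccccc1 | intermediate
15 | (2R,3R,4R)-4-methoxyflavan bearing the 5,7-diacetoxy-4'-benzyloxyflavon-8-yl group on C3 (C4 drawn as the expected epimer) | CO[C@H]1c2c(OCc3ccccc3)cc(OCc3ccccc3)cc2O[C@@H](c2ccc(OCc3ccccc3)cc2)[C@@H]1c1c(OC(C)=O)cc(OC(C)=O)c2c(=O)cc(-c3ccc(OCc4ccccc4)cc3)oc12 | intermediate
16 | (2R,3R,4R)-flavan-4-ol corresponding to 15 (C4 drawn as the expected epimer) | O[C@H]1c2c(OCc3ccccc3)cc(OCc3ccccc3)cc2O[C@@H](c2ccc(OCc3ccccc3)cc2)[C@@H]1c1c(OC(C)=O)cc(OC(C)=O)c2c(=O)cc(-c3ccc(OCc4ccccc4)cc3)oc12 | intermediate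
17 | (2R,3S)-5,7,4'-tri-O-benzylflavanone bearing the 5,7-diacetoxy-4'-benzyloxyflavon-8-yl group on C3 | O=C1c2c(OCc3ccccc3)cc(OCc3ccccc3)cc2O[C@@H](c2ccc(OCc3ccccc3)cc2)[C@@H]1c1c(OC(C)=O)cc(OC(C)=O)c2c(=O)cc(-c3ccc(OCc4ccccc4)cc3)oc12 | intermediate
18 | (2R,3S)-5,7,4'-tri-O-benzylflavanone bearing the 5,7-dihydroxy-4'-benzyloxyflavon-8-yl group on C3 | O=C1c2c(OCc3ccccc3)cc(OCc3ccccc3)cc2O[C@@H](c2ccc(OCc3ccccc3)cc2)[C@@H]1c1c(O)cc(O)c2c(=O)cc(-c3ccc(OCc4ccccc4)cc3)oc12 | intermediate
19 | pyridinium salt of the 7''-O-sulfate of 18 | O=C1c2c(OCc3ccccc3)cc(OCc3ccccc3)cc2O[C@@H](c2ccc(OCc3ccccc3)cc2)[C@@H]1c1c(OS(=O)(=O)[O-])cc(O)c2c(=O)cc(-c3ccc(OCc4ccccc4)cc3)oc12.c1cc[nH+]cc1 | intermediate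
20 | sodium salt of the 7''-O-sulfate of 18 | O=C1c2c(OCc3ccccc3)cc(OCc3ccccc3)cc2O[C@@H](c2ccc(OCc3ccccc3)cc2)[C@@H]1c1c(OS(=O)(=O)[O-])cc(O)c2c(=O)cc(-c3ccc(OCc4ccccc4)cc3)oc12.[Na+] | intermediate
21 | sodium salt of the target | O=C1c2c(O)cc(O)cc2O[C@@H](c2ccc(O)cc2)[C@@H]1c1c(OS(=O)(=O)[O-])cc(O)c2c(=O)cc(-c3ccc(O)cc3)oc12.[Na+] | intermediate
22 | CNP0271389.1, (2R,3S)-3,8''-linked flavanone–flavone 7''-O-hydrogen sulfate | O=C1c2c(O)cc(O)cc2O[C@@H](c2ccc(O)cc2)[C@@H]1c1c(OS(=O)(=O)O)cc(O)c2c(=O)cc(-c3ccc(O)cc3)oc12 | target

## Step count and least certain steps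

Total: 14 steps. Longest linear sequence: 12 steps (steps 1–5, 7 and 9–14).

**Step 9 (key step).**
- What may go wrong: addition to the hindered alkene may be slow, so that Friedel–Crafts self-condensation of the heterodiene precursor and alkylation of ring A of the product take over. The chiral ion pair may discriminate the alkene faces poorly. The product may re-ionise at C4 and eliminate.
- Why: the alkene is less nucleophilic than the phloroglucinol-type rings present, and a chiral ion pair limits the temperature and acid strength that can be used.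
- Fallback: setting out from 10, 12 and 13, the cycloaddition is run without a chiral catalyst, with Sc(OTf)3 (10–20 mol %) in CH2Cl2 or MeCN at rt to 40 °C. These conditions are free to be more forcing because they no longer have to carry the enantiocontrol. The product is the racemic cycloadduct, 15 together with its mirror image ent-15 F1. Steps 10 and 11 are applied to the racemate (16 with ent-16 F2, then 17 with ent-17 F3). The enantiomers are separated at the ketone stage, where only one diastereomer exists, by preparative chromatography on a chiral stationary phase. The route is rejoined at 17.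

**Step 10.**
- What may go wrong: loss of H3 from the C4 cation to give a flav-3-ene, which destroys C3, or premature loss of the 7''-O-acetate followed by ring closure of O7'' onto C4.
- Why: the cation is long-lived, and H3 is axial and aligned with the empty orbital.
- Fallback: setting out from 15, the benzylic methyl ether is oxidised directly with DDQ (1.3 equiv) in CH2Cl2–aqueous pH 7 buffer at 0 °C → rt. Hydride abstraction from C4–H gives the aryl-stabilised methoxycarbenium ion, which water converts into the ketone. This returns at 17 and bypasses 16 and step 11; it makes no new compound (F0).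

**Step 7.**
- What may go wrong: slow carbopalladation at the di-ortho-substituted C8, leading to reduction of the iodide, arylation at the internal carbon of the electron-rich styrene, or loss of the 7-O-acetate.
- Why: steric shielding of the aryl–palladium bond by the acetoxy group and the ring oxygen.
- Fallback: setting out from 9 and 5, cross-metathesis of 9 with vinylboronic acid pinacol ester (second-generation Grubbs catalyst, CH2Cl2, 40 °C) gives (E)-2-[2-(4-benzyloxyphenyl)ethenyl]-4,4,5,5-tetramethyl-1,3,2-dioxaborolane F4. Suzuki–Miyaura coupling of F4 with the unprotected iodide 5 (PdCl2(dppf), K2CO3, dioxane–H2O, 80 °C) gives (E)-2-(4-benzyloxyphenyl)-8-[2-(4-benzyloxyphenyl)ethenyl]-5,7-dihydroxy-4H-chromen-4-one F5. Here the alkene geometry is already fixed and no carbopalladation is needed. Acetylation under the conditions of step 5 returns the route at 10.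

**Step 4.**
- What may go wrong: loss of the 4'-O-benzyl ether as well, or loss or migration of iodine under warm acid.
- Why: the selectivity rests only on the peri assistance at O5, and an iodophenol can be protodeiodinated.
- Fallback: setting out from 2, the 4'-OH alone is benzylated (BnBr 1.1 equiv, K2CO3, acetone, reflux) to 4'-O-benzyl-7-O-(methoxymethyl)apigenin F6. The chelated 5-OH is then capped (NaH, MOMCl, DMF) to give 4'-O-benzyl-5,7-bis-O-(methoxymethyl)apigenin F7. Iodination (NIS, MeCN, no acid) gives 4'-O-benzyl-8-iodo-5,7-bis-O-(methoxymethyl)apigenin F8. Mild HCl in MeOH–THF at 40 °C removes both acetals without touching a benzyl ether and returns at 5.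

**Step 1.**
- What may go wrong: over-alkylation at O4' and mixtures of mono-ethers.
- Why: the chloromethyl ether is very reactive and discriminates little between the two phenoxides once both are present.
- Fallback: setting out from 1, peracetylation (Ac2O, pyridine) gives apigenin 5,7,4'-triacetate F9. Thiophenol and imidazole in N-methylpyrrolidone at 0 °C remove only the most activated 7-O-acetate to give 5,4'-di-O-acetylapigenin F10. MOMCl and iPr2NEt in CH2Cl2 give 5,4'-di-O-acetyl-7-O-(methoxymethyl)apigenin F11. K2CO3 in MeOH removes the acetates and returns at 2.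

## Further compounds

F1 | step 9 | ent-15, the (2S,3S,4S) enantiomer of 15 | CO[C@@H]1c2c(OCc3ccccc3)cc(OCc3ccccc3)cc2O[C@H](c2ccc(OCc3ccccc3)cc2)[C@H]1c1c(OC(C)=O)cc(OC(C)=O)c2c(=O)cc(-c3ccc(OCc4ccccc4)cc3)oc12
F2 | step 9 | ent-16, the (2S,3S,4S) enantiomer of 16 | O[C@@H]1c2c(OCc3ccccc3)cc(OCc3ccccc3)cc2O[C@H](c2ccc(OCc3ccccc3)cc2)[C@H]1c1c(OC(C)=O)cc(OC(C)=O)c2c(=O)cc(-c3ccc(OCc4ccccc4)cc3)oc12
F3 | step 9 | ent-17, the (2S,3R) enantiomer of 17 | O=C1c2c(OCc3ccccc3)cc(OCc3ccccc3)cc2O[C@H](c2ccc(OCc3ccccc3)cc2)[C@H]1c1c(OC(C)=O)cc(OC(C)=O)c2c(=O)cc(-c3ccc(OCc4ccccc4)cc3)oc12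
F0 | step 10 | none | none
F4 | step 7 | (E)-2-[2-(4-benzyloxyphenyl)ethenyl]-4,4,5,5-tetramethyl-1,3,2-dioxaborolane | CC1(C)OB(/C=C/c2ccc(OCc3ccccc3)cc2)OC1(C)C
F5 | step 7 | (E)-2-(4-benzyloxyphenyl)-8-[2-(4-benzyloxyphenyl)ethenyl]-5,7-dihydroxy-4H-chromen-4-one | O=c1cc(-c2ccc(OCc3ccccc3)cc2)oc2c(/C=C/c3ccc(OCc4ccccc4)cc3)c(O)cc(O)c12
F6 | step 4 | 4'-O-benzyl-7-O-(methoxymethyl)apigenin | O=c1cc(-c2ccc(OCc3ccccc3)cc2)oc2cc(OCOC)cc(O)c12
F7 | step 4 | 4'-O-benzyl-5,7-bis-O-(methoxymethyl)apigenin | O=c1cc(-c2ccc(OCc3ccccc3)cc2)oc2cc(OCOC)cc(OCOC)c12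
F8 | step 4 | 4'-O-benzyl-8-iodo-5,7-bis-O-(methoxymethyl)apigenin | O=c1cc(-c2ccc(OCc3ccccc3)cc2)oc2c(I)c(OCOC)cc(OCOC)c12
F9 | step 1 | apigenin 5,7,4'-triacetate | CC(=O)Oc1ccc(-c2cc(=O)c3c(OC(C)=O)cc(OC(C)=O)cc3o2)cc1
F10 | step 1 | 5,4'-di-O-acetylapigenin | CC(=O)Oc1ccc(-c2cc(=O)c3c(OC(C)=O)cc(O)cc3o2)cc1
F11 | step 1 | 5,4'-di-O-acetyl-7-O-(methoxymethyl)apigenin | COCOc1cc(OC(C)=O)c2c(=O)cc(-c3ccc(OC(C)=O)cc3)oc2c1
A1 | alternative 1 | (2R,3S)-5,7-dihydroxy-4'-O-benzylflavanone bearing the 5,4'-di-O-benzyl-7-O-(methoxymethyl)flavon-8-yl group on C3 | O=C1c2c(O)cc(O)cc2O[C@@H](c2ccc(OCc3ccccc3)cc2)[C@@H]1c1c(OCOC)cc(OCc3ccccc3)c2c(=O)cc(-c3ccc(OCc4ccccc4)cc3)oc12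
A2 | alternative 1 | (2R,3S)-2-(4-benzyloxyphenyl)-3-[5,4'-di-O-benzyl-7-O-(methoxymethyl)flavon-8-yl]-5-(phenylsulfinyl)-2,3-dihydro-4H-pyran-4-one | O=C1C(S(=O)c2ccccc2)=CO[C@@H](c2ccc(OCc3ccccc3)cc2)[C@@H]1c1c(OCOC)cc(OCc3ccccc3)c2c(=O)cc(-c3ccc(OCc4ccccc4)cc3)oc12
A3 | alternative 1 | 1-methoxy-1,3-bis(trimethylsilyloxy)buta-1,3-diene | COC(O[Si](C)(C)C)=CC(=C)O[Si](C)(C)C
A4 | alternative 2 | 3-[2-hydroxy-4-ethoxy-6-(triisopropylsilyloxy)phenyl]-4-(tert-butyldimethylsilyloxy)-5,7,4'-tri-O-benzylflavan | CC(C)(C)[Si](C)(C)O[C@H]1c2c(OCc3ccccc3)cc(OCc3ccccc3)cc2O[C@@H](c2ccc(OCc3ccccc3)cc2)[C@@H]1c1c(O[Si](C(C)C)(C(C)C)C(C)C)cc(OCC)cc1O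
A5 | alternative 2 | 3-[(triisopropylsilyloxy)ethynyl]-4-(tert-butyldimethylsilyloxy)-5,7,4'-tri-O-benzylflavan | CC(C)(C)[Si](C)(C)O[C@H]1c2c(OCc3ccccc3)cc(OCc3ccccc3)cc2O[C@@H](c2ccc(OCc3ccccc3)cc2)[C@@H]1C#CO[Si](C(C)C)(C(C)C)C(C)C
A6 | alternative 2 | 3-ethoxycyclobut-2-en-1-one | CCOC1=CC(=O)C1
A7 | alternative 3 | (2R,3S)-5,7-di-O-benzylflavanone with 4'-O-benzyl carbonate, bearing the 5,4'-di-O-benzyl-7-O-(methoxymethyl)flavon-8-yl group on C3 | O=C1c2c(OCc3ccccc3)cc(OCc3ccccc3)cc2O[C@@H](c2ccc(OC(=O)OCc3ccccc3)cc2)[C@@H]1c1c(OCOC)cc(OCc3ccccc3)c2c(=O)cc(-c3ccc(OCc4ccccc4)cc3)oc12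
A8 | alternative 3 | trans-4-[4-(benzyloxycarbonyloxy)phenyl]-3-[5,4'-di-O-benzyl-7-O-(methoxymethyl)flavon-8-yl]oxetan-2-one | O=C1O[C@@H](c2ccc(OC(=O)OCc3ccccc3)cc2)[C@@H]1c1c(OCOC)cc(OCc3ccccc3)c2c(=O)cc(-c3ccc(OCc4ccccc4)cc3)oc12
A9 | alternative 3 | 3,5-bis(benzyloxy)-2-(trimethylsilyl)phenyl trifluoromethanesulfonate | C[Si](C)(C)c1c(OCc2ccccc2)cc(OCc2ccccc2)cc1OS(=O)(=O)C(F)(F)F
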